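**Retrosynthetic overview**
- Target (1S,4R) ⇐ triol 17. C4–H is installed last by chiral-phosphoric-acid transfer hydrogenation of the o-quinone methide formed from the C4 tertiary alcohol and the free naphthol; C1 (S) comes from CBS reduction of the 4-hydroxy-1-tetralone 15.
- 15 ⇐ β-keto ester 13 ⇐ 3-aryl-4-methoxyphthalide 8 + allyl acrylate 9. A Michael–Dieckmann annulation forms C3–C4, then C1–C2, and opens the lactone in the same operation.
- 8 ⇐ ortho-lithiated N,N-diethyl-3-methoxybenzamide + naphthaldehyde 4; 4 ⇐ 8-methoxynaphthalen-1-ol by SEM protection and directed ortho-formylation.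
- Ring order: both arenes are bought; the temporary γ-lactone is closed in step 3; the carbocycle C1–C2–C3–C4–C4a–C8a is closed in step 4 as the lactone opens.
- Feature used: C4 is bonded to C4a and to naphthyl C2′ and lies ortho to C8a, so it maps onto the acidic, doubly benzylic C3 of a 3-aryl-4-methoxyphthalide whose lactone carbonyl is already C1 on C8a.

Key step: step 4

**Remarks and assumptions**
- Locants follow the target throughout: C1 carries the secondary OH, C4 the naphthyl group, C5 the OMe.
- ArSEM = 8-methoxy-1-{[2-(trimethylsilyl)ethoxy]methoxy}naphthalen-2-yl.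
- The naphthol is protected as a SEM rather than a MOM acetal. It directs lithiation equally well, and fluoride removes it without acid, which would ionise the C4 tertiary benzylic alcohol.
- The antipode of the phosphoric acid in step 8 is not assigned in advance; the one found to give (4R) is used.

**Route**

Step 1
Reactants: 1 8-methoxynaphthalen-1-ol
Product: 2 8-methoxy-1-{[2-(trimethylsilyl)ethoxy]methoxy}naphthalene
Conditions: NaH, DMF, 0 °C; SEMCl, 0 °C → rt
Reagents that add atoms: 2-(trimethylsilyl)ethoxymethyl chloride (SEMCl), C[Si](C)(C)CCOCCl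
Why: Williamson-type O-alkylation of the sodium naphtholate with the reactive chloromethyl ether should give the SEM acetal, which directs the next lithiation and later leaves with fluoride.

Step 2
Reactants: 2 8-methoxy-1-{[2-(trimethylsilyl)ethoxy]methoxy}naphthalene
Product: 4 8-methoxy-1-{[2-(trimethylsilyl)ethoxy]methoxy}naphthalene-2-carbaldehyde, via 2-lithio SEM ether 3 (not isolated)
Conditions: n-BuLi, TMEDA, Et2O, 0 °C → rt; DMF, −78 °C → rt; aq. NH4Cl
Reagents that add atoms: N,N-dimethylformamide (DMF), CN(C)C=O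
Why: Directed ortho-metalation, in which the chelating OCH2O acetal is a stronger director than the methoxy group, should place lithium at C2 (C8 is blocked), and formylation with DMF then gives the 2-carbaldehyde.

Step 3
Reactants: 5 N,N-diethyl-3-methoxybenzamide; 4 8-methoxy-1-{[2-(trimethylsilyl)ethoxy]methoxy}naphthalene-2-carbaldehyde
Product: 8 4-methoxy-3-(ArSEM)isobenzofuran-1(3H)-one (racemic), via ortho-lithiated benzamide 6 (not isolated), via hydroxy amide 7 (not isolated)
Conditions: 5, s-BuLi, TMEDA, THF, −78 °C; 4, −78 → 0 °C; aq. NH4Cl; crude, AcOH, PhMe, 90 °C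
Reagents that add atoms: none
Why: Directed ortho-metalation at C2 between the cooperating amide and methoxy groups, 1,2-addition of the aryllithium to the aldehyde and weak-acid lactonisation of the hydroxy amide with loss of diethylamine form the 3-arylphthalide while the SEM acetal survives; the new C3 centre is racemic and is erased by deprotonation in step 4.

Step 4
Reactants: 8 4-methoxy-3-(ArSEM)isobenzofuran-1(3H)-one; 9 allyl acrylate
Product: 13 allyl 4-hydroxy-5-methoxy-4-(ArSEM)-1-oxo-1,2,3,4-tetrahydronaphthalene-2-carboxylate (racemic; C2 epimers/enol), via lithiated phthalide 10 (not isolated), via Michael adduct enolate 11 (not isolated), via bridged lithium alkoxide 12 (not isolated)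
Conditions: LiHMDS (1.15 equiv), THF, −78 °C; 9 (1.2 equiv, slow addition), −78 → −20 °C; AcOH, −78 °C; pH 7 buffer
Reagents that add atoms: none
Why: LiHMDS removes the doubly benzylic C3–H of the phthalide (future C4) to give the delocalised 1-lithiooxy-isobenzofuran 10, a soft tertiary carbanion that adds 1,4 to allyl acrylate (C3–C4) and gives ester enolate 11. The enolate carbon (C2) then acylates on the lactone carbonyl in a Dieckmann-type 6-exo-trig (6-enolexo) closure through the oxygen-bridged tetrahedral adduct 12, which collapses by expelling the C4 alkoxide; proton transfer from C2 stores the product as the stabilised β-keto ester enolate and so prevents retro-Claisen reversal. This is the Michael–Dieckmann (Hauser–Kraus-type) annulation of phthalide anions with acrylates, here with a 3-aryl phthalide that has no leaving group at C3, so the lactone oxygen remains as the C4 tertiary alcohol. C4 and C2 form without control, which is harmless because C2 loses its ester in step 5 and C4 is planarised in step 8. The selectivity needed is chemoselectivity: conjugate rather than carbonyl addition is secured by the soft anion and the unhindered acrylate β-carbon, acrylate oligomerisation is limited by slow addition to the preformed anion at −78 °C, and dehydration to the 4-aryl-1-naphthol is avoided by the cold buffered quench and by the protected naphthol, which cannot form a quinone methide.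

Step 5
Reactants: 13 allyl 4-hydroxy-5-methoxy-4-(ArSEM)-1-oxo-1,2,3,4-tetrahydronaphthalene-2-carboxylate
Product: 15 4-hydroxy-5-methoxy-4-(ArSEM)-3,4-dihydronaphthalen-1(2H)-one (racemic), via β-keto acid 14 (not isolated)
Conditions: Pd(OAc)2 (5 mol %), PPh3 (20 mol %), HCO2H, Et3N, THF, rt
Reagents that add atoms: none
Why: Tsuji deallylation, in which Pd(0) ionises the allyl ester to a π-allyl complex that formate reduces to propene, frees the β-keto acid, which decarboxylates at room temperature in a buffered medium that leaves the tertiary benzylic alcohol and the SEM acetal untouched.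

Step 6
Reactants: 15 4-hydroxy-5-methoxy-4-(ArSEM)-3,4-dihydronaphthalen-1(2H)-one
Product: 16 (1S)-5-methoxy-4-(ArSEM)-1,2,3,4-tetrahydronaphthalene-1,4-diol (both C4 epimers)
Conditions: (R)-Me-CBS (20 mol %), BH3·SMe2 (2 equiv), THF, −20 °C; MeOH
Reagents that add atoms: none
Why: Corey–Bakshi–Shibata reduction, in which the (R)-oxazaborolidine distinguishes the aryl flank from the CH2 flank of the tetralone and delivers hydride to the Re face of C1, should set (1S) by catalyst control in both C4 epimers, whose C4 configuration is erased in step 8.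

Step 7
Reactants: 16 (1S)-5-methoxy-4-(ArSEM)-1,2,3,4-tetrahydronaphthalene-1,4-diol
Product: 17 (1S)-4-(1-hydroxy-8-methoxynaphthalen-2-yl)-5-methoxy-1,2,3,4-tetrahydronaphthalene-1,4-diol (both C4 epimers)
Conditions: TBAF, THF–DMPU, 50 °C; aq. NH4Cl
Reagents that add atoms: none
Why: Fluoride attacks silicon and the SEM group fragments to fluorotrimethylsilane, ethene and formaldehyde, releasing the naphtholate under basic conditions in which neither benzylic alcohol ionises.

Step 8
Reactants: 17 (1S)-4-(1-hydroxy-8-methoxynaphthalen-2-yl)-5-methoxy-1,2,3,4-tetrahydronaphthalene-1,4-diol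
Product: 19 (1S,4R)-4-(1-hydroxy-8-methoxynaphthalen-2-yl)-5-methoxy-1,2,3,4-tetrahydronaphthalen-1-ol, via ortho-quinone methide 18 (not isolated)
Conditions: TRIP (10 mol %, antipode giving the (4R)-product), Hantzsch ester (1.5 equiv), CH2Cl2, rt
Reagents that add atoms: none
Why: Chiral-phosphoric-acid-catalysed dehydration of the o-hydroxybenzylic tertiary alcohol gives quinone methide 18, and asymmetric transfer hydrogenation (1,4-hydride addition from the Hantzsch ester inside the hydrogen-bonded complex, known for 1,1-diaryl carbinols with an ortho OH) should deliver hydride to the C4 face that leaves the naphthyl group trans to the C1 hydroxyl, giving (4R), while the C1 carbinol, meta to the OMe and without cation stabilisation, should not ionise.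

**Compound list**
1 | 8-methoxynaphthalen-1-ol | COc1cccc2cccc(O)c12 | starting material
2 | 8-methoxy-1-{[2-(trimethylsilyl)ethoxy]methoxy}naphthalene | COc1cccc2cccc(OCOCC[Si](C)(C)C)c12 | intermediate
3 | [8-methoxy-1-{[2-(trimethylsilyl)ethoxy]methoxy}naphthalen-2-yl]lithium | COc1cccc2ccc([Li])c(OCOCC[Si](C)(C)C)c12 | intermediate
4 | 8-methoxy-1-{[2-(trimethylsilyl)ethoxy]methoxy}naphthalene-2-carbaldehyde | COc1cccc2ccc(C=O)c(OCOCC[Si](C)(C)C)c12 | intermediate
5 | N,N-diethyl-3-methoxybenzamide | CCN(CC)C(=O)c1cccc(OC)c1 | starting material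
6 | [2-(diethylcarbamoyl)-6-methoxyphenyl]lithium | CCN(CC)C(=O)c1cccc(OC)c1[Li] | intermediate
7 | N,N-diethyl-2-[hydroxy(8-methoxy-1-{[2-(trimethylsilyl)ethoxy]methoxy}naphthalen-2-yl)methyl]-3-methoxybenzamide (racemic) | CCN(CC)C(=O)c1cccc(OC)c1C(O)c1ccc2cccc(OC)c2c1OCOCC[Si](C)(C)C | intermediate
8 | 4-methoxy-3-(8-methoxy-1-{[2-(trimethylsilyl)ethoxy]methoxy}naphthalen-2-yl)isobenzofuran-1(3H)-one (racemic) | COc1cccc2c1C(c1ccc3cccc(OC)c3c1OCOCC[Si](C)(C)C)OC2=O | intermediate
9 | allyl acrylate (prop-2-en-1-yl prop-2-enoate) | C=CC(=O)OCC=C | starting material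
10 | lithium 4-methoxy-3-(8-methoxy-1-{[2-(trimethylsilyl)ethoxy]methoxy}naphthalen-2-yl)isobenzofuran-1-olate | [Li]OC1=C2C=CC=C(OC)C2=C(c2ccc3cccc(OC)c3c2OCOCC[Si](C)(C)C)O1 | intermediate
11 | lithium enolate of allyl 3-[7-methoxy-3-oxo-1-(8-methoxy-1-{[2-(trimethylsilyl)ethoxy]methoxy}naphthalen-2-yl)-1,3-dihydroisobenzofuran-1-yl]propanoate | COc1cccc2c1C(CC=C(O[Li])OCC=C)(c1ccc3cccc(OC)c3c1OCOCC[Si](C)(C)C)OC2=O | intermediate
12 | lithium 2-(allyloxycarbonyl)-5-methoxy-4-(8-methoxy-1-{[2-(trimethylsilyl)ethoxy]methoxy}naphthalen-2-yl)-1,2,3,4-tetrahydro-1,4-epoxynaphthalen-1-olate | COc1cccc2c1C1(c3ccc4cccc(OC)c4c3OCOCC[Si](C)(C)C)CC(C(=O)OCC=C)C2(O[Li])O1 | intermediate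
13 | allyl 4-hydroxy-5-methoxy-4-(8-methoxy-1-{[2-(trimethylsilyl)ethoxy]methoxy}naphthalen-2-yl)-1-oxo-1,2,3,4-tetrahydronaphthalene-2-carboxylate (racemic; C2 epimers/enol) | COc1cccc2c1C(O)(c1ccc3cccc(OC)c3c1OCOCC[Si](C)(C)C)CC(C(=O)OCC=C)C2=O | intermediate
14 | 4-hydroxy-5-methoxy-4-(8-methoxy-1-{[2-(trimethylsilyl)ethoxy]methoxy}naphthalen-2-yl)-1-oxo-1,2,3,4-tetrahydronaphthalene-2-carboxylic acid | COc1cccc2c1C(O)(c1ccc3cccc(OC)c3c1OCOCC[Si](C)(C)C)CC(C(=O)O)C2=O | intermediate
15 | 4-hydroxy-5-methoxy-4-(8-methoxy-1-{[2-(trimethylsilyl)ethoxy]methoxy}naphthalen-2-yl)-3,4-dihydronaphthalen-1(2H)-one (racemic) | COc1cccc2c1C(O)(c1ccc3cccc(OC)c3c1OCOCC[Si](C)(C)C)CCC2=O | intermediate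
16 | (1S)-5-methoxy-4-(8-methoxy-1-{[2-(trimethylsilyl)ethoxy]methoxy}naphthalen-2-yl)-1,2,3,4-tetrahydronaphthalene-1,4-diol (both C4 epimers) | COc1cccc2c1C(O)(c1ccc3cccc(OC)c3c1OCOCC[Si](C)(C)C)CC[C@@H]2O | intermediate
17 | (1S)-4-(1-hydroxy-8-methoxynaphthalen-2-yl)-5-methoxy-1,2,3,4-tetrahydronaphthalene-1,4-diol (both C4 epimers) | COc1cccc2c1C(O)(c1ccc3cccc(OC)c3c1O)CC[C@@H]2O | intermediate
18 | 2-[(4S)-4-hydroxy-8-methoxy-3,4-dihydronaphthalen-1(2H)-ylidene]-8-methoxynaphthalen-1(2H)-one | COc1cccc2c1C(=C1C=Cc3cccc(OC)c3C1=O)CC[C@@H]2O | intermediate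
19 | (1S,4R)-4-(1-hydroxy-8-methoxynaphthalen-2-yl)-5-methoxy-1,2,3,4-tetrahydronaphthalen-1-ol | COc1cccc2c1[C@@H](c1ccc3cccc(OC)c3c1O)CC[C@@H]2O | target

**Step count**
Total steps: 8. Longest linear sequence: 8 steps (1 → 19; 5 enters at step 3 and 9 at step 4).

**Steps most likely to fail**

Step 4. Conjugate addition of the congested tertiary carbanion may be too slow to compete with anionic oligomerisation of the acrylate. The closure may also reverse through attack of the C4 alkoxide on C1, or the adduct may lose water during isolation. The fallback sets out from 8 and comes back at 15, making the two ring bonds in separate operations. Lithiated 8 is C-allylated with allyl bromide (LiHMDS, THF, −78 °C) to give 3-allyl-4-methoxy-3-(ArSEM)isobenzofuran-1(3H)-one F1. Lemieux–Johnson cleavage (OsO4 cat., NaIO4, 2,6-lutidine, dioxane–water) gives 2-[7-methoxy-3-oxo-1-(ArSEM)-1,3-dihydroisobenzofuran-1-yl]acetaldehyde F2, which is reduced at once with NaBH4 (MeOH, 0 °C) to 3-(2-hydroxyethyl)-4-methoxy-3-(ArSEM)isobenzofuran-1(3H)-one F3. Appel iodination (I2, PPh3, imidazole) gives 3-(2-iodoethyl)-4-methoxy-3-(ArSEM)isobenzofuran-1(3H)-one F4. Iodine–lithium exchange with t-BuLi (2 equiv, Et2O–pentane, −78 °C) generates a primary alkyllithium that acylates on the lactone carbonyl (C1–C2, anionic cycloacylation of an ω-iodo ester), and the bridged adduct opens to ketone 15 on work-up.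

Step 8. Hydride may reach both faces of the quinone methide if catalyst and C1 centre are mismatched or if the E and Z quinone methides react through different faces. Prolonged acid exposure may also eliminate the C1 hydroxyl through the 3,4-alkene with aromatisation. The fallback sets out from 17 and comes back at 19, replacing catalyst control by substrate direction. Catalytic diphenyl phosphate (toluene, rt, no hydride donor) dehydrates 17 to the conjugated alkene (1S)-4-(1-hydroxy-8-methoxynaphthalen-2-yl)-5-methoxy-1,2-dihydronaphthalen-1-ol F5. Hydroxyl-directed hydrogenation with Crabtree's catalyst ([Ir(cod)(PCy3)(py)]PF6, H2, CH2Cl2) then delivers H2 from the face of the homoallylic C1 hydroxyl, so that H enters C4 cis to OH and the naphthyl group ends trans, which is (4R).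

Step 6. A mismatch between the oxazaborolidine and one C4 epimer may lower the facial selectivity at C1 for half of the material, and uncatalysed reduction by borane may add a racemic background. The fallback sets out from 15 and comes back at 16, replacing asymmetric reduction by resolution. NaBH4 (MeOH, 0 °C) gives the stereorandom 5-methoxy-4-(ArSEM)-1,2,3,4-tetrahydronaphthalene-1,4-diol F6. Candida antarctica lipase B with vinyl acetate (MTBE, 30 °C) should acylate the (1R)-carbinols, the usual preference for 1-aryl alkanols, to (1R)-4-hydroxy-5-methoxy-4-(ArSEM)-1,2,3,4-tetrahydronaphthalen-1-yl acetate F7. The unreacted (1S)-diol is compound 16 and is separated by chromatography; F7 can be returned to 15 by methanolysis and oxidation.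

**Further compounds**
F1 | step 4 | 3-allyl-4-methoxy-3-(8-methoxy-1-{[2-(trimethylsilyl)ethoxy]methoxy}naphthalen-2-yl)isobenzofuran-1(3H)-one (racemic) | COc1cccc2c1C(CC=C)(c1ccc3cccc(OC)c3c1OCOCC[Si](C)(C)C)OC2=O
F2 | step 4 | 2-[7-methoxy-3-oxo-1-(8-methoxy-1-{[2-(trimethylsilyl)ethoxy]methoxy}naphthalen-2-yl)-1,3-dihydroisobenzofuran-1-yl]acetaldehyde (racemic) | COc1cccc2c1C(CC=O)(c1ccc3cccc(OC)c3c1OCOCC[Si](C)(C)C)OC2=O
F3 | step 4 | 3-(2-hydroxyethyl)-4-methoxy-3-(8-methoxy-1-{[2-(trimethylsilyl)ethoxy]methoxy}naphthalen-2-yl)isobenzofuran-1(3H)-one (racemic) | COc1cccc2c1C(CCO)(c1ccc3cccc(OC)c3c1OCOCC[Si](C)(C)C)OC2=O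
F4 | step 4 | 3-(2-iodoethyl)-4-methoxy-3-(8-methoxy-1-{[2-(trimethylsilyl)ethoxy]methoxy}naphthalen-2-yl)isobenzofuran-1(3H)-one (racemic) | COc1cccc2c1C(CCI)(c1ccc3cccc(OC)c3c1OCOCC[Si](C)(C)C)OC2=O
F5 | step 8 | (1S)-4-(1-hydroxy-8-methoxynaphthalen-2-yl)-5-methoxy-1,2-dihydronaphthalen-1-ol | COc1cccc2c1C(c1ccc3cccc(OC)c3c1O)=CC[C@@H]2O
F6 | step 6 | 5-methoxy-4-(8-methoxy-1-{[2-(trimethylsilyl)ethoxy]methoxy}naphthalen-2-yl)-1,2,3,4-tetrahydronaphthalene-1,4-diol (all stereoisomers) | COc1cccc2c1C(O)(c1ccc3cccc(OC)c3c1OCOCC[Si](C)(C)C)CCC2O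
F7 | step 6 | (1R)-4-hydroxy-5-methoxy-4-(8-methoxy-1-{[2-(trimethylsilyl)ethoxy]methoxy}naphthalen-2-yl)-1,2,3,4-tetrahydronaphthalen-1-yl acetate (both C4 epimers) | COc1cccc2c1C(O)(c1ccc3cccc(OC)c3c1OCOCC[Si](C)(C)C)CC[C@H]2OC(C)=O
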